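**Retrosynthetic overview**

1. The target is a longipin-2-en-1-one (C1 ketone, C2=C3(CH3), C4 and C11 the cyclobutane CH groups next to C3 and C1, C5 the cyclobutane CH bearing C6(CH3)2, C7(OR)–C8H2–C9(OR), C10 the quaternary cyclobutane C–CH3). Its two identical esters come from an anti-7,9-diol, the enone from a C1 silyloxy / C3 methylidene pair, and the diol from a 7,9-dione that one chiral reducing catalyst converts at both carbonyl groups.
2. Key disconnection C7–C8: the enolate of a C9 methyl ketone (C8) condenses with a C7 ester in a bridging Claisen condensation. This closes the seven-membered ring C5–C11 onto a bicyclo[3.1.1]heptane and creates the dione.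
3. Enabling feature: C8 is the only CH2 between C7 and C9, each flanked on its other side by a fully substituted carbon (C6 with two methyls, C10 of the cyclobutane). The C6 and C9 arms sit cis-1,3 on cyclobutane carbons C5 and C10, both anti to the C1–C3 bridge, so there is one possible enolate and one acyl acceptor, held close together.
4. The cyclobutane and the six-membered ring are formed together by an intramolecular vinylketene–alkene [2+2] cycloaddition of an acyclic trienoic acid. Its single C1 stereocentre (asymmetric vinylogous Mukaiyama aldol) controls C4, C10 and C11 and later becomes the C1 ketone; the C6 arm is then attached to the cyclobutanone carbon C5.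
5. Ring order: four- and six-membered rings in one step, then the seven-membered ring (key step).

Key step: step 11

Note on names: C1–C11 as defined in line 1 are used for all intermediates; "syn" and "anti" on C5 and C10 mean towards and away from the C1–C2–C3 bridge.

Assumption: the (S,S)-enantiomer of the bisphosphoramide catalyst of step 4 is taken to direct the dienol ether to the Si face of the dienal; if the sense is the opposite, its antipode is used.

**Step 1**
Reactants: 1 (E)-3-methylpent-2-en-4-yn-1-ol
Product: 2 (E)-3-methylpenta-2,4-dien-1-ol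
Conditions: H2 (1 atm), Pd/CaCO3 poisoned with Pb(OAc)2, quinoline, EtOAc, rt
Reagents that add atoms: none
Why: Semi-hydrogenation of the terminal alkyne over lead-poisoned palladium should stop at the vinyl group and leave the E-trisubstituted alkene untouched.

**Step 2**
Reactants: 2 (E)-3-methylpenta-2,4-dien-1-ol
Product: 3 (E)-3-methylpenta-2,4-dienal
Conditions: MnO2, CH2Cl2, rt
Reagents that add atoms: none
Why: MnO2 oxidation of an allylic (dienylic) alcohol is chemoselective for the aldehyde and does not isomerise the E-alkene.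

**Step 3**
Reactants: 4 methyl 3-methylbut-2-enoate
Product: 6 tert-butyl[(1-methoxy-3-methylbuta-1,3-dien-1-yl)oxy]dimethylsilane, via lithium dienolate 5 (not isolated)
Conditions: LiN(iPr)2, THF, −78 °C; then TBSCl, DMPU, −78 °C → rt
Reagents that add atoms: tert-butyldimethylsilyl chloride, CC(C)(C)[Si](C)(C)Cl
Why: γ-Deprotonation gives the extended dienolate 5, which is silylated on oxygen (silyl ketene acetal formation) to the dienol ether needed for the vinylogous Mukaiyama aldol reaction.

**Step 4**
Reactants: 3 (E)-3-methylpenta-2,4-dienal; 6 tert-butyl[(1-methoxy-3-methylbuta-1,3-dien-1-yl)oxy]dimethylsilane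
Product: 8 methyl (2E,5S,6E)-5-hydroxy-3,7-dimethylnona-2,6,8-trienoate, via trichlorosilyl ether 7 (not isolated)
Conditions: SiCl4, chiral bisphosphoramide Lewis base [(S,S), N,N′-dimethyl-1,1′-binaphthyl-2,2′-diamine-derived, 2 mol %], iPr2NEt (10 mol %), CH2Cl2, −78 °C; then aq. NaHCO3
Reagents that add atoms: none
Why: In this vinylogous Mukaiyama aldol reaction the phosphoramide-bound trichlorosilyl cation activates the aldehyde and the dienol ether attacks through its γ-carbon on the Si face, which sets C1 (5S in 8) under catalyst control and gives the 2E-enoate.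

**Step 5**
Reactants: 8 methyl (2E,5S,6E)-5-hydroxy-3,7-dimethylnona-2,6,8-trienoate
Product: 9 methyl (2E,5S,6E)-5-[(tert-butyldimethylsilyl)oxy]-3,7-dimethylnona-2,6,8-trienoate
Conditions: TBSCl, imidazole, DMF, rt
Reagents that add atoms: tert-butyldimethylsilyl chloride, CC(C)(C)[Si](C)(C)Cl
Why: Silyl ether formation at the secondary allylic alcohol prevents lactonisation and provides the bulky C1 substituent that steers step 7.

**Step 6**
Reactants: 9 methyl (2E,5S,6E)-5-[(tert-butyldimethylsilyl)oxy]-3,7-dimethylnona-2,6,8-trienoate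
Product: 11 (2E,5S,6E)-5-[(tert-butyldimethylsilyl)oxy]-3,7-dimethylnona-2,6,8-trienoic acid, via lithium carboxylate 10 (not isolated)
Conditions: LiOH, THF/MeOH/H2O, rt; then aq. HCl to pH 4, 0 °C
Reagents that add atoms: lithium hydroxide, [Li+].[OH-]
Why: Saponification of the unhindered methyl enoate, with cold, mild acidification so that the allylic silyl ether and the diene survive.

**Step 7**
Reactants: 11 (2E,5S,6E)-5-[(tert-butyldimethylsilyl)oxy]-3,7-dimethylnona-2,6,8-trienoic acid
Product: 14 (1R,4S,5R,7R)-4-[(tert-butyldimethylsilyl)oxy]-7-ethenyl-7-methyl-2-methylidenebicyclo[3.1.1]heptan-6-one, via acid chloride 12 (not isolated), via vinylketene 13 (not isolated)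
Conditions: 1-chloro-N,N,2-trimethylprop-1-en-1-amine, CH2Cl2, 0 °C; then slow addition to Et3N, toluene, 110 °C (high dilution)
Reagents that add atoms: none
Why: Dehydrochlorination at the C3 methyl group (cis to the acyl group) gives vinylketene 13, which undergoes an intramolecular ketene–alkene [2+2] cycloaddition: the ketene carbonyl carbon bonds to C11 and the ketene α-carbon to C10, the terminus that best carries positive charge (tertiary, allylic), so the bridged bicyclo[3.1.1]heptan-6-one forms; the E-alkene geometry places the C10 methyl syn and the vinyl anti, and C4, C10, C11 follow from C1, whose C–H lies inside towards the cis methyl (A(1,3) strain) so that the tether adds to one face and the silyloxy group ends on the side of the C5 carbonyl.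

**Step 8**
Reactants: 14 (1R,4S,5R,7R)-4-[(tert-butyldimethylsilyl)oxy]-7-ethenyl-7-methyl-2-methylidenebicyclo[3.1.1]heptan-6-one; 15 methyl 2-methylpropanoate
Product: 18 tertiary methyl oxalate of the C5 aldol adduct, via lithium enolate 16 (not isolated), via lithium alkoxide 17 (not isolated)
Conditions: LiN(iPr)2, THF, −78 °C (15 → 16); add 14; then ClC(O)CO2Me, −78 → 0 °C
Reagents that add atoms: methyl chlorooxoacetate, COC(=O)C(=O)Cl
Why: The strained, non-enolisable cyclobutanone (both α-carbons are bridgeheads) should accept the ester enolate in an aldol addition, and the tertiary alkoxide 17 is O-acylated in the same flask to the oxalate needed for radical deoxygenation; the configuration of the carbinol carbon is of no consequence because C5 becomes a radical in step 9.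

**Step 9**
Reactants: 18 tertiary methyl oxalate of the C5 aldol adduct
Product: 19 methyl ester with C5–H syn and the C(CH3)2CO2CH3 arm anti
Conditions: Bu3SnH, AIBN, toluene, 110 °C
Reagents that add atoms: none
Why: Barton–McCombie-type radical deoxygenation of the tertiary oxalate releases the C5 radical, which should take hydrogen on its syn face because the bulky carbon arm settles in the less crowded anti position (the syn position is flanked by C1 with its silyloxy group and by C3, the anti position only by the planar vinyl group on C10), placing the C6 arm cis to the C9 arm.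

**Step 10**
Reactants: 19 methyl ester with C5–H syn and the C(CH3)2CO2CH3 arm anti
Product: 20 keto ester (C10 acetyl in place of vinyl)
Conditions: Pd(Quinox)Cl2 (5 mol %), AgSbF6 (12 mol %), aq. tBuOOH, CH2Cl2, 0 °C → rt
Reagents that add atoms: tert-butyl hydroperoxide, CC(C)(C)OO
Why: Ligand-controlled Markovnikov Wacker oxidation should convert only the monosubstituted vinyl group into the methyl ketone and leave the 1,1-disubstituted methylidene group alone.

**Step 11**
Reactants: 20 keto ester (C10 acetyl in place of vinyl)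
Product: 23 (1S)-1-[(tert-butyldimethylsilyl)oxy]-3-methylidenelongipinane-7,9-dione, via potassium enolate 21 (not isolated), via potassium dionate 22 (not isolated)
Conditions: KOtBu (2.5 equiv), THF (0.01 M), 0 → 40 °C; then aq. HCl, 0 °C
Reagents that add atoms: none
Why: KOtBu deprotonates the only enolisable position of 20, the C8 methyl group of the C9 ketone (C6 and C10 are fully substituted, C4 and C11 are cyclobutane bridgeheads), and enolate 21 adds to the C7 ester carbonyl; loss of methoxide gives the dione, which is deprotonated at C8 at once to the stabilised enolate 22, and this pulls the reversible condensation to the product side. The closest known reaction type is the intramolecular Claisen (Dieckmann-type) condensation of a methyl ketone enolate with an α,α-disubstituted ester, the usual entry to 4,4-dialkylcycloalkane-1,3-diones. The seven-membered ring C5–C6–C7–C8–C9–C10–C11 is closed in the 7-exo-trig mode by an exocyclic enolate (7-enolexo-exo-trig) across the cyclobutane, which completes the tricyclic skeleton. No stereocentre is formed: C7 and C9 leave the step as trigonal carbons of the same kind, which is what allows one catalyst to set both carbinols in step 12. The step needs chemoselectivity for C-acylation inside the molecule over intermolecular condensation, and this should be secured by the cis-1,3 placement of the two arms on C5 and C10 (both anti to the C1–C3 bridge and close in space), by the absence of any other acidic C–H or reactive carbonyl group, and by high dilution.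

**Step 12**
Reactants: 23 (1S)-1-[(tert-butyldimethylsilyl)oxy]-3-methylidenelongipinane-7,9-dione
Product: 24 (1S,7R,9R)-1-[(tert-butyldimethylsilyl)oxy]-3-methylidenelongipinane-7,9-diol
Conditions: (S)-2-methyl-CBS-oxazaborolidine (0.5 equiv), catecholborane, toluene, −40 → 0 °C; then MeOH, H2O
Reagents that add atoms: none
Why: In this Corey–Bakshi–Shibata reduction the catalyst distinguishes at each ketone the fully substituted α-carbon (C10 or C6, large) from the C8 methylene (small) and should give the R carbinol at both C9 and C7, that is the anti-diol; the two faces of each carbonyl differ in the substrate only through the remote six-membered ring, so nothing opposes the catalyst, and catecholborane does not hydroborate the methylidene group at this temperature.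

**Step 13**
Reactants: 24 (1S,7R,9R)-1-[(tert-butyldimethylsilyl)oxy]-3-methylidenelongipinane-7,9-diol; 25 3-methylbut-2-enoyl chloride
Product: 26 (1S,7R,9R)-1-[(tert-butyldimethylsilyl)oxy]-3-methylidenelongipinane-7,9-diyl bis(3-methylbut-2-enoate)
Conditions: 25 (3 equiv in all), pyridine, DMAP, CH2Cl2, 0 → 35 °C
Reagents that add atoms: 3-methylbut-2-enoyl chloride, CC(C)=CC(=O)Cl
Why: DMAP-catalysed esterification (nucleophilic acyl substitution through the acylpyridinium ion) acylates both hindered secondary alcohols with the C1 oxygen still silylated, each hydroxyl group taking up one molecule of the acid chloride, so that a second molecule of 25 is consumed as the reagent named above; any deconjugated 3-methylbut-3-enoate formed through the vinylketene would be re-conjugated by the base of step 15.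

**Step 14**
Reactants: 26 (1S,7R,9R)-1-[(tert-butyldimethylsilyl)oxy]-3-methylidenelongipinane-7,9-diyl bis(3-methylbut-2-enoate)
Product: 27 (1S,7R,9R)-1-hydroxy-3-methylidenelongipinane-7,9-diyl bis(3-methylbut-2-enoate)
Conditions: HF·pyridine, THF, 0 °C → rt
Reagents that add atoms: none
Why: Fluoride-mediated desilylation frees the C1 hydroxyl group without touching the two unsaturated esters.

**Step 15**
Reactants: 27 (1S,7R,9R)-1-hydroxy-3-methylidenelongipinane-7,9-diyl bis(3-methylbut-2-enoate)
Product: 29 (4R,5S,7R,9R,10R,11R)-1-oxolongipin-2-ene-7,9-diyl bis(3-methylbut-2-enoate), via methylidene ketone 28 (not isolated)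
Conditions: 1,1,1-triacetoxy-1,1-dihydro-1,2-benziodoxol-3(1H)-one, CH2Cl2, rt; then DBU (0.2 equiv), rt
Reagents that add atoms: none
Why: Dess–Martin oxidation of the C1 carbinol gives the β,γ-unsaturated ketone 28, which DBU should isomerise through its C2 dienolate to the more stable conjugated, endocyclic enone; C11 is a bridgehead and cannot epimerise.

**Compound list**

1 | (E)-3-methylpent-2-en-4-yn-1-ol | OC/C=C(\C)C#C | starting material
2 | (E)-3-methylpenta-2,4-dien-1-ol | OC/C=C(\C)C=C | intermediate
3 | (E)-3-methylpenta-2,4-dienal | O=C/C=C(\C)C=C | intermediate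
4 | methyl 3-methylbut-2-enoate | COC(=O)C=C(C)C | starting material
5 | lithium 1-methoxy-3-methylbuta-1,3-dien-1-olate (enolate geometry not defined) | COC([O-])=CC(C)=C.[Li+] | intermediate
6 | tert-butyl[(1-methoxy-3-methylbuta-1,3-dien-1-yl)oxy]dimethylsilane (ketene acetal geometry not defined) | COC(O[Si](C)(C)C(C)(C)C)=CC(C)=C | intermediate
7 | methyl (2E,5S,6E)-3,7-dimethyl-5-[(trichlorosilyl)oxy]nona-2,6,8-trienoate | COC(=O)/C=C(\C)C[C@H](O[Si](Cl)(Cl)Cl)/C=C(\C)C=C | intermediate
8 | methyl (2E,5S,6E)-5-hydroxy-3,7-dimethylnona-2,6,8-trienoate | COC(=O)/C=C(\C)C[C@H](O)/C=C(\C)C=C | intermediate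
9 | methyl (2E,5S,6E)-5-[(tert-butyldimethylsilyl)oxy]-3,7-dimethylnona-2,6,8-trienoate | COC(=O)/C=C(\C)C[C@H](O[Si](C)(C)C(C)(C)C)/C=C(\C)C=C | intermediate
10 | lithium (2E,5S,6E)-5-[(tert-butyldimethylsilyl)oxy]-3,7-dimethylnona-2,6,8-trienoate | [Li+].[O-]C(=O)/C=C(\C)C[C@H](O[Si](C)(C)C(C)(C)C)/C=C(\C)C=C | intermediate
11 | (2E,5S,6E)-5-[(tert-butyldimethylsilyl)oxy]-3,7-dimethylnona-2,6,8-trienoic acid | OC(=O)/C=C(\C)C[C@H](O[Si](C)(C)C(C)(C)C)/C=C(\C)C=C | intermediate
12 | (2E,5S,6E)-5-[(tert-butyldimethylsilyl)oxy]-3,7-dimethylnona-2,6,8-trienoyl chloride | ClC(=O)/C=C(\C)C[C@H](O[Si](C)(C)C(C)(C)C)/C=C(\C)C=C | intermediate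
13 | (5S,6E)-5-[(tert-butyldimethylsilyl)oxy]-7-methyl-3-methylidenenona-1,6,8-trien-1-one (vinylketene) | O=C=CC(=C)C[C@H](O[Si](C)(C)C(C)(C)C)/C=C(\C)C=C | intermediate
14 | (1R,4S,5R,7R)-4-[(tert-butyldimethylsilyl)oxy]-7-ethenyl-7-methyl-2-methylidenebicyclo[3.1.1]heptan-6-one (carbonyl carbon is C5; on C10 methyl syn, vinyl anti; C1 silyloxy group on the side of C5) | C=C[C@@]1(C)[C@@H]2[C@@H](O[Si](C)(C)C(C)(C)C)CC(=C)[C@H]1C2=O | intermediate
15 | methyl 2-methylpropanoate | COC(=O)C(C)C | starting material
16 | lithium 1-methoxy-2-methylprop-1-en-1-olate | COC([O-])=C(C)C.[Li+] | intermediate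
17 | lithium alkoxide of the aldol adduct of 14: C5 carries OLi (drawn syn) and C(CH3)2CO2CH3 (drawn anti) | C=C[C@@]1(C)[C@@H]2[C@@H](O[Si](C)(C)C(C)(C)C)CC(=C)[C@H]1[C@]2([O-])C(C)(C)C(=O)OC.[Li+] | intermediate
18 | tertiary methyl oxalate: C5 carries O–C(O)–CO2CH3 (drawn syn) and C(CH3)2CO2CH3 (drawn anti); rest as 14 | C=C[C@@]1(C)[C@@H]2[C@@H](O[Si](C)(C)C(C)(C)C)CC(=C)[C@H]1[C@]2(OC(=O)C(=O)OC)C(C)(C)C(=O)OC | intermediate
19 | methyl ester: C5 is CH with H syn and C(CH3)2CO2CH3 anti; C10 methyl syn, vinyl anti; (1S) silyloxy; C3 methylidene | C=C[C@@]1(C)[C@@H]2[C@@H](O[Si](C)(C)C(C)(C)C)CC(=C)[C@H]1[C@@H]2C(C)(C)C(=O)OC | intermediate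
20 | keto ester: as 19 with acetyl (C9 ketone, C8 methyl) anti on C10 | CC(=O)[C@@]1(C)[C@@H]2[C@@H](O[Si](C)(C)C(C)(C)C)CC(=C)[C@H]1[C@@H]2C(C)(C)C(=O)OC | intermediate
21 | potassium enolate of 20 (C9–OK, C8 methylidene) | C=C([O-])[C@@]1(C)[C@@H]2[C@@H](O[Si](C)(C)C(C)(C)C)CC(=C)[C@H]1[C@@H]2C(C)(C)C(=O)OC.[K+] | intermediate
22 | potassium enolate of dione 23 | O=C1C=C([O-])[C@@]2(C)[C@@H]3[C@@H](O[Si](C)(C)C(C)(C)C)CC(=C)[C@H]2[C@@H]3C1(C)C.[K+] | intermediate
23 | (1S)-1-[(tert-butyldimethylsilyl)oxy]-3-methylidenelongipinane-7,9-dione (C3 carries =CH2 in place of CH3; C4, C5, C10, C11 arranged as in the target) | O=C1CC(=O)[C@@]2(C)[C@@H]3[C@@H](O[Si](C)(C)C(C)(C)C)CC(=C)[C@H]2[C@@H]3C1(C)C | intermediate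
24 | (1S,7R,9R)-1-[(tert-butyldimethylsilyl)oxy]-3-methylidenelongipinane-7,9-diol (anti-diol; 9-OH on the C11 side, 7-OH on the C4 side) | O[C@@H]1C[C@@H](O)[C@@]2(C)[C@@H]3[C@@H](O[Si](C)(C)C(C)(C)C)CC(=C)[C@H]2[C@@H]3C1(C)C | intermediate
25 | 3-methylbut-2-enoyl chloride | CC(C)=CC(=O)Cl | starting material
26 | (1S,7R,9R)-1-[(tert-butyldimethylsilyl)oxy]-3-methylidenelongipinane-7,9-diyl bis(3-methylbut-2-enoate) | CC(C)=CC(=O)O[C@@H]1C[C@@H](OC(=O)C=C(C)C)[C@@]2(C)[C@@H]3[C@@H](O[Si](C)(C)C(C)(C)C)CC(=C)[C@H]2[C@@H]3C1(C)C | intermediate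
27 | (1S,7R,9R)-1-hydroxy-3-methylidenelongipinane-7,9-diyl bis(3-methylbut-2-enoate) | CC(C)=CC(=O)O[C@@H]1C[C@@H](OC(=O)C=C(C)C)[C@@]2(C)[C@@H]3[C@@H](O)CC(=C)[C@H]2[C@@H]3C1(C)C | intermediate
28 | (7R,9R)-3-methylidene-1-oxolongipinane-7,9-diyl bis(3-methylbut-2-enoate) | CC(C)=CC(=O)O[C@@H]1C[C@@H](OC(=O)C=C(C)C)[C@@]2(C)[C@@H]3C(=O)CC(=C)[C@H]2[C@@H]3C1(C)C | intermediate
29 | (4R,5S,7R,9R,10R,11R)-1-oxolongipin-2-ene-7,9-diyl bis(3-methylbut-2-enoate) | CC(C)=CC(=O)O[C@@H]1C[C@@H](OC(=O)C=C(C)C)[C@@]2(C)[C@@H]3C(=O)C=C(C)[C@H]2[C@@H]3C1(C)C | target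

**Step count and risks**

Total step count: 15. Longest linear sequence: 14 steps (from 1 through steps 1, 2 and 4–15; step 3 prepares 6 from 4).

The three steps most likely to fail:

Step 9. What may go wrong: hydrogen-atom transfer to the C5 radical on the face anti to the C1–C3 bridge (poor or reversed facial selectivity). This would leave the C6 arm syn, trans to the C9 arm, and make the ring closure of step 11 impossible. Fallback (C5 is fixed by the ring and not by the reagent): it sets out from 14. The aldolate 17 of step 8 is trapped with TMSCl in place of methyl chlorooxoacetate to give the C5 trimethylsilyl ether F1; the enolate is expected to enter on the same anti face that the tin hydride prefers in the failure case, so the carbon arm is anti. Oxidation of the vinyl group under the conditions of step 10 gives the methyl ketone F2, and KOtBu closes the seven-membered ring as in step 11 to give the C5-silyloxy dione F3, in which C5 is a ring-fusion carbon. CBS reduction as in step 12 gives the diol F4, and acylation of both hydroxyl groups with 25 as in step 13 gives the bis-ester F5. PPTS in MeOH removes only the trimethylsilyl group to give the tertiary alcohol F6, and KN(SiMe3)2 followed by methyl chlorooxoacetate gives the tertiary oxalate F7. Bu3SnH/AIBN then generates a C5 radical that is locked in the tricycle and can take hydrogen only on its open syn face; the product is 26, where the route is rejoined.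

Step 7. What may go wrong: oligomerisation of the dienyl-substituted vinylketene and loss of facial discrimination at the temperature needed for dehydrochlorination. Fallback (keteniminium salt in place of the ketene): it sets out from 11. Coupling with pyrrolidine (EDC·HCl, DMAP, CH2Cl2) gives the pyrrolidine amide F8. Tf2O and 2,4,6-collidine in ClCH2CH2Cl (−20 → 40 °C) convert it, by O-triflation and loss of triflic acid from the C3 methyl group, into the vinylketeniminium triflate F9. This far stronger electrophile should undergo the same intramolecular [2+2] cycloaddition at low temperature under the same A(1,3) control to give the cyclobutaniminium triflate F10. Aqueous NaHCO3 hydrolyses F10 to 14, where the route is rejoined.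

Step 12. What may go wrong: loss of catalyst control (slow hydride delivery to the two hindered carbonyl groups, enolisation of the β-diketone by the borane, uncatalysed background reduction). Fallback (enzyme control for the first carbinol, substrate control for the second, which also installs one ester): it sets out from 23. An R-selective ketoreductase (NADPH, iPrOH, phosphate buffer/DMSO, 30 °C) reduces one carbonyl group only, to give the 9-hydroxy-7-ketone F11. An Evans–Tishchenko reaction (SmI2 cat., 3-methylbut-2-enal, THF, −10 °C) then delivers hydride inside the samarium-bound hemiacetal to C7 cis to the C9 oxygen and leaves the C9 3-methylbut-2-enoate, to give the mono-ester F12. Acylation of the C7 hydroxyl group with 25 (pyridine, DMAP) gives 26, where the route is rejoined.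

**Further compounds**

F1 | step 9 | C5 trimethylsilyl ether of the aldol adduct (methyl ester; C10 vinyl; carbon arm anti) | C=C[C@@]1(C)[C@@H]2[C@@H](O[Si](C)(C)C(C)(C)C)CC(=C)[C@H]1[C@]2(O[Si](C)(C)C)C(C)(C)C(=O)OC
F2 | step 9 | methyl ketone (C10 acetyl) with C5 trimethylsilyloxy group | CC(=O)[C@@]1(C)[C@@H]2[C@@H](O[Si](C)(C)C(C)(C)C)CC(=C)[C@H]1[C@]2(O[Si](C)(C)C)C(C)(C)C(=O)OC
F3 | step 9 | (1S)-1-[(tert-butyldimethylsilyl)oxy]-3-methylidene-5-[(trimethylsilyl)oxy]longipinane-7,9-dione | O=C1CC(=O)[C@@]2(C)[C@@H]3[C@@H](O[Si](C)(C)C(C)(C)C)CC(=C)[C@H]2[C@]3(O[Si](C)(C)C)C1(C)C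
F4 | step 9 | (1S,7R,9R)-1-[(tert-butyldimethylsilyl)oxy]-3-methylidene-5-[(trimethylsilyl)oxy]longipinane-7,9-diol | O[C@@H]1C[C@@H](O)[C@@]2(C)[C@@H]3[C@@H](O[Si](C)(C)C(C)(C)C)CC(=C)[C@H]2[C@]3(O[Si](C)(C)C)C1(C)C
F5 | step 9 | 7,9-bis(3-methylbut-2-enoate) of F4 | CC(C)=CC(=O)O[C@@H]1C[C@@H](OC(=O)C=C(C)C)[C@@]2(C)[C@@H]3[C@@H](O[Si](C)(C)C(C)(C)C)CC(=C)[C@H]2[C@]3(O[Si](C)(C)C)C1(C)C
F6 | step 9 | C5 tertiary alcohol of 26 | CC(C)=CC(=O)O[C@@H]1C[C@@H](OC(=O)C=C(C)C)[C@@]2(C)[C@@H]3[C@@H](O[Si](C)(C)C(C)(C)C)CC(=C)[C@H]2[C@]3(O)C1(C)C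
F7 | step 9 | C5 tertiary methyl oxalate of 26 | CC(C)=CC(=O)O[C@@H]1C[C@@H](OC(=O)C=C(C)C)[C@@]2(C)[C@@H]3[C@@H](O[Si](C)(C)C(C)(C)C)CC(=C)[C@H]2[C@]3(OC(=O)C(=O)OC)C1(C)C
F8 | step 7 | (2E,5S,6E)-5-[(tert-butyldimethylsilyl)oxy]-3,7-dimethyl-1-(pyrrolidin-1-yl)nona-2,6,8-trien-1-one | O=C(/C=C(\C)C[C@H](O[Si](C)(C)C(C)(C)C)/C=C(\C)C=C)N1CCCC1
F9 | step 7 | vinylketeniminium triflate (pyrrolidinium ylidene analogue of 13) | C=C(C[C@H](O[Si](C)(C)C(C)(C)C)/C=C(\C)C=C)C=C=[N+]1CCCC1.[O-]S(=O)(=O)C(F)(F)F
F10 | step 7 | cyclobutaniminium triflate (C5=N+ pyrrolidinium analogue of 14) | C=C[C@@]1(C)[C@@H]2[C@@H](O[Si](C)(C)C(C)(C)C)CC(=C)[C@H]1C2=[N+]3CCCC3.[O-]S(=O)(=O)C(F)(F)F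
F11 | step 12 | (1S,9R)-1-[(tert-butyldimethylsilyl)oxy]-9-hydroxy-3-methylidenelongipinan-7-one | O=C1C[C@@H](O)[C@@]2(C)[C@@H]3[C@@H](O[Si](C)(C)C(C)(C)C)CC(=C)[C@H]2[C@@H]3C1(C)C
F12 | step 12 | (1S,7R,9R)-1-[(tert-butyldimethylsilyl)oxy]-7-hydroxy-3-methylidenelongipinan-9-yl 3-methylbut-2-enoate | O[C@@H]1C[C@@H](OC(=O)C=C(C)C)[C@@]2(C)[C@@H]3[C@@H](O[Si](C)(C)C(C)(C)C)CC(=C)[C@H]2[C@@H]3C1(C)C
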